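The earlier runs and the new flask stem from a simulated flask on assumed constants, and the scatter is random.

Time was what I looked at first: in the ochre flask the left-handed product read 38.3 % at 8.00 h and 39.3 % at 12.0 h, so the late readings could show how the product divides.

| setting | ochre | amber | flask |
|---|---|---|---|
| left-handed substrate | 0.80 M | 0.80 M | 0.80 M |
| right-handed substrate | 0.80 M | 0.80 M | 0.80 M |
| coupling partner | 2.5 equiv | 2.5 equiv | 2.50 equiv |
| free catalyst | 0.1 mol% | 0.1 mol% | 0.1 mol% |
| racemization catalyst | 0.27 mol% | 0.41 mol% | 0.27 mol% |
| impurity | 96 µM | 96 µM | 96 µM |
| remark | the very flask that is asked about, followed so far | run made earlier |  |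
| time |  |  | 40 h |

| run | time / h | left-handed product / % | right-handed product / % | left-handed substrate / % |
|---|---|---|---|---|
| ochre | 1.50 | 24.4 | 10.7 | 33.7 |
| ochre | 3.00 | 30.9 | 14.7 | 28.9 |
| ochre | 5.00 | 34.7 | 15.1 | 27.6 |
| ochre | 6.00 | 35.8 | 14.2 | 26.4 |
| ochre | 8.00 | 38.3 | 16.3 | 24.7 |
| ochre | 10.0 | 36.5 | 17.8 | 21.7 |
| ochre | 12.0 | 39.3 | 16.8 | 21.8 |
| amber | 6.00 | 36.8 | 17.0 | 22.8 |
| amber | 12.0 | 39.9 | 17.6 | 22.8 |
| amber | 15.0 | 39.1 | 18.5 | 21.1 |
| amber | 25.0 | 40.2 | 16.1 | 21.2 |
| amber | 30.0 | 40.8 | 19.9 | 23.7 |
| amber | 40.0 | 38.9 | 20.4 | 20.1 |

(readings scatter by 1 percentage point)

- free catalyst is single-handed; left-handed substrate and right-handed substrate are mirror images of each other, charged as a racemate, each of them at the stated concentration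
- an excess is the difference of the two amounts in percent of their sum
- an excess is below zero if the other one leads

- left-handed product and right-handed product together, in percent of the left-handed substrate and right-handed substrate charged together, at 40 h
- excess of left-handed product over right-handed product in the product at 40 h
- whether the exchange between left-handed substrate and right-handed substrate keeps pace with the reaction: how far the product's excess at 40 h gets from its value without exchange to its value with instant exchange (above 80 % keeps pace, below 20 % hardly takes part, else lags behind)

I began with two extreme versions of the ochre flask, counting everything as fractions of the combined charge. Without exchange, each substrate feeds its own product and no other, so at 12.0 h the left-handed substrate should have stood at 10.7 %. It read 21.8 %, twice that.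

With instant exchange, the two substrates stay equal, at 21.9 % each at that time, and the products form in a constant ratio at any conversion. The ochre reading of the left-handed substrate had gone 98.7 % of the way from the first value to the second, so, within the scatter, I placed the ochre flask beside the instant extreme and judged that the exchange keeps pace. The remaining gap is a small correction: the ratio in which the products form at a given moment is the selectivity factor multiplied by the quotient of the two substrates at that moment, and the ochre readings at 12.0 h can't tell that quotient from unity.

So I summed the left-handed and the right-handed product from 8.00 h to 12.0 h and took their quotient as the selectivity factor, the ratio of left-handed to right-handed coupling at equal substrates, which read 2.24. That gave an excess of 38.3 %. For the yield I took the amber run's last reading, 59.3 %.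

The forecast, made from the same runs, gave 58.5 %, 37 % and keeps pace: “Exchange therefore outruns coupling”.

The flask gave 57.4 % and 39.0 %, and its exchange keeps pace, 93 % of the way.

    coupling partner + free catalyst + right-handed substrate → free catalyst + right-handed product (k = 4.00 M⁻² min⁻¹)
    left-handed substrate + racemization catalyst ⇌ right-handed substrate + racemization catalyst, rate k2*[racemization catalyst]*[left-handed substrate] forward; the back reaction follows from the equilibrium constant (k = 29.0 M⁻¹ min⁻¹)
    coupling partner + free catalyst + left-handed substrate → free catalyst + left-handed product (k = 9.30 M⁻² min⁻¹)
    free catalyst + impurity → spent catalyst (k = 1300 M⁻¹ min⁻¹)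
    2 coupling partner → self-condensation product (k = 0.00430 M⁻¹ min⁻¹)

The half-life of the left-handed substrate by its forward exchange step alone, at the charged concentrations, was 0.18 h. My excess from the selectivity factor lay 0.70 percentage points below the result. The flask with 0.025 mol% of free catalyst reached 20.9 % of combined product; the same factor assigns 14.4 % of the charge to left-handed product, and that flask held 14.6 %.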